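**Retrosynthetic overview**

1. No ring is formed: rings A, B and C and both stereocentres (2R,3S) are bought as (+)-catechin 1. The only bonds made are two aryl ester C–O bonds; the only bonds broken at the end are six benzyl ether C–O bonds.
2. Both galloyl units come from 3,4,5-tris(benzyloxy)benzoic acid 2 through its acid chloride 3.
3. Disconnection at O7–acyl: phenol acylation of 1 with 3 while the catechol is masked in the flask with phenylboronic acid 4 (boronates 5 and 6), giving monoester 7.
4. Disconnection at O3'–acyl (key step): acylation of 7 with 3 directed by a catalyst anchored reversibly at the 3-OH, giving diester 8; hydrogenolysis then gives target 9.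
5. Order: O7 ester first, O3' ester last (so the migration-prone catechol monoester never meets base), then neutral debenzylation.

**Assumptions**

- The SMILES is read as the (2R,3S) flavan-3-ol, i.e. (+)-catechin, carrying galloyl esters at O7 and O3', with 3-OH, 5-OH and 4'-OH free.
- In ring A the 7-OH is taken to be the kinetically preferred phenol (more acidic, flanked by two CH; the 5-OH is peri to C4). This is argued on steric and acidity grounds, not on a demonstrated precedent.
- The catalyst of step 3 is (4S)-2-methoxy-5,5-dimethyl-4-[2-(1-methyl-1H-imidazol-2-yl)phenyl]-3-(propan-2-yl)-1,3-oxazolidine, SMILES COC1OC(C)(C)[C@H](c2ccccc2-c2nccn2C)N1C(C)C. It is a reagent made separately (amino alcohol plus DMF dimethyl acetal, as for known alkoxy-exchange catalysts) and is not counted; its (4R) enantiomer is the first alternative if (4S) is the mismatched one.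

**Route**

Step 1
Reactants: 2 3,4,5-tris(benzyloxy)benzoic acid
Product: 3 3,4,5-tris(benzyloxy)benzoyl chloride
Conditions: (COCl)2 (1.5 equiv), DMF (cat.), CH2Cl2, 0 → 23 °C; evaporate, use crude
Reagents that add atoms: oxalyl chloride, O=C(Cl)C(=O)Cl
Why: DMF-catalysed (Vilsmeier-type) conversion of a carboxylic acid to its acid chloride; benzyl ethers are inert and there is no stereocentre.

Step 2
Reactants: 1 (+)-catechin; 3 3,4,5-tris(benzyloxy)benzoyl chloride; 4 phenylboronic acid
Product: 7 7-O-[3,4,5-tris(benzyloxy)benzoyl]-(+)-catechin, via catechin 3',4'-O-phenylboronate 5 (not isolated), via 7-O-aroyl catechin 3',4'-O-phenylboronate 6 (not isolated)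
Conditions: 4 (1.05 equiv), 4 Å MS, THF, 23 °C, 1 h; then i-Pr2NEt (1.1 equiv), 3 (1.0 equiv, slow addition), −40 → 0 °C; then pinacol (1.5 equiv), 23 °C; chromatography
Reagents that add atoms: none
Why: Einhorn-type O-acylation of a phenol by an acid chloride under transient boronate protection: 4 ties up the catechol as a five-membered boronate, the aliphatic 3-OH does not react without a nucleophilic catalyst, the 7-OH reacts ahead of the peri-hindered 5-OH and the new meta ester then deactivates the remaining ring A phenol, and pinacol finally takes the boron off; C2 and C3 are untouched.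

Step 3
Reactants: 7 7-O-[3,4,5-tris(benzyloxy)benzoyl]-(+)-catechin; 3 3,4,5-tris(benzyloxy)benzoyl chloride
Product: 8 7,3'-di-O-[3,4,5-tris(benzyloxy)benzoyl]-(+)-catechin
Conditions: 3 (1.05 equiv, slow addition), (4S)-2-methoxy-5,5-dimethyl-4-[2-(1-methyl-1H-imidazol-2-yl)phenyl]-3-(propan-2-yl)-1,3-oxazolidine (15 mol%), 2,6-lutidine (1.5 equiv), 2,6-lutidine·HCl (5 mol%), 4 Å MS, THF (0.05 M), −20 °C; AcOH quench
Reagents that add atoms: none
Why: Proposed new method: reversible-covalent scaffolding catalysis extended from vicinal diols to a remote phenol: the catalyst's N,O-acetal carbon exchanges its OMe for the only aliphatic hydroxyl of 7 (the 3-OH, exchange catalysed by lutidinium chloride), its imidazole takes the aroyl group from 3 as an acylimidazolium held about 4–5 Å from O3 by the rigid ortho-phenylene arm, and from there it can reach O3' (estimated about 4.6–5.7 Å from O3 as ring B rotates) but not O4' (on the rotation axis, about 6.5 Å away) or O5 (behind the C3–O3 bond, screened by C4 H2 and deactivated by the meta ester), so intramolecular acyl transfer gives the 3'-ester, whose ortho ester deactivates the 4'-OH, and exchange with fresh 7 turns the catalyst over, while the weak base leaves the catechol un-ionised so that neither background acylation nor 3'→4' acyl migration competes; the closest known chemistry is alkoxy-exchange scaffolding catalysis for site-selective acylation and silylation of cis-1,2-diols, together with peptide- or aminopyridine-catalysed site-selective acylation of polyols; no stereocentre is formed or touched.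

Step 4
Reactants: 8 7,3'-di-O-[3,4,5-tris(benzyloxy)benzoyl]-(+)-catechin
Product: 9 catechin 7,3'-di-O-gallate
Conditions: H2 (1 atm), 20% Pd(OH)2/C, THF–EtOAc 1:1, AcOH (1 vol%), 23 °C
Reagents that add atoms: none
Why: Heterogeneous catalytic hydrogenolysis of six benzyl aryl ethers under aprotic, slightly acidic conditions, which leaves the aryl esters, the chroman C2–O1 bond and both stereocentres intact and gives the catechol monoester no base with which to migrate.

**Compound list**

1 | (+)-catechin, (2R,3S)-2-(3,4-dihydroxyphenyl)-3,4-dihydro-2H-chromene-3,5,7-triol | Oc1cc(O)c2c(c1)O[C@H](c1ccc(O)c(O)c1)[C@@H](O)C2 | starting material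
2 | 3,4,5-tris(benzyloxy)benzoic acid | O=C(O)c1cc(OCc2ccccc2)c(OCc2ccccc2)c(OCc2ccccc2)c1 | starting material
3 | 3,4,5-tris(benzyloxy)benzoyl chloride | O=C(Cl)c1cc(OCc2ccccc2)c(OCc2ccccc2)c(OCc2ccccc2)c1 | intermediate
4 | phenylboronic acid | OB(O)c1ccccc1 | starting material
5 | catechin 3',4'-O-phenylboronate, (2R,3S)-2-(2-phenyl-1,3,2-benzodioxaborol-5-yl)-3,4-dihydro-2H-chromene-3,5,7-triol | Oc1cc(O)c2c(c1)O[C@H](c1ccc3OB(c4ccccc4)Oc3c1)[C@@H](O)C2 | intermediate
6 | 7-O-[3,4,5-tris(benzyloxy)benzoyl]catechin 3',4'-O-phenylboronate (2R,3S) | O=C(Oc1cc(O)c2c(c1)O[C@H](c1ccc3OB(c4ccccc4)Oc3c1)[C@@H](O)C2)c1cc(OCc2ccccc2)c(OCc2ccccc2)c(OCc2ccccc2)c1 | intermediate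
7 | 7-O-[3,4,5-tris(benzyloxy)benzoyl]-(+)-catechin, (2R,3S)-2-(3,4-dihydroxyphenyl)-3,5-dihydroxy-3,4-dihydro-2H-chromen-7-yl 3,4,5-tris(benzyloxy)benzoate | O=C(Oc1cc(O)c2c(c1)O[C@H](c1ccc(O)c(O)c1)[C@@H](O)C2)c1cc(OCc2ccccc2)c(OCc2ccccc2)c(OCc2ccccc2)c1 | intermediate
8 | 7,3'-di-O-[3,4,5-tris(benzyloxy)benzoyl]-(+)-catechin (aroyl esters at O7 of ring A and O3' of ring B; 3-OH, 5-OH and 4'-OH free; 2R,3S) | O=C(Oc1cc(O)c2c(c1)O[C@H](c1ccc(O)c(OC(=O)c3cc(OCc4ccccc4)c(OCc4ccccc4)c(OCc4ccccc4)c3)c1)[C@@H](O)C2)c1cc(OCc2ccccc2)c(OCc2ccccc2)c(OCc2ccccc2)c1 | intermediate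
9 | catechin 7,3'-di-O-gallate (2R,3S) | O=C(Oc1cc(O)c2c(c1)O[C@H](c1ccc(O)c(OC(=O)c3cc(O)c(O)c(O)c3)c1)[C@@H](O)C2)c1cc(O)c(O)c(O)c1 | target

**Step count and risks**

Total step count: 4. Longest linear sequence: 4 steps (2 → 3 → 7 → 8 → 9); 3 steps from 1.

The three steps most likely to fail:

Step 3 (the new directed acylation; risks are poor 3'/4' discrimination, 5-O-acylation, or background reaction). The fallback uses known chemistry, sets out from 7 and comes back at 8. Compound 7 is acylated with 3 (1.0 equiv) and i-Pr2NEt in THF at −40 °C with no directing catalyst. The catechol is mono-acylated without regiocontrol, giving 8 together with its regioisomer 7,4'-di-O-[3,4,5-tris(benzyloxy)benzoyl]-(+)-catechin F1. The two are separated by preparative HPLC on an acidified eluent. F1 is then stirred with a trace of Et3N in THF, which re-establishes the 8/F1 mixture by the known 1,2-acyl migration between the oxygens of a catechol monoester, and is recycled through the separation.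

Step 2 (risk: insufficient 7-O over 5-O selectivity). The fallback sets out from 1 and comes back at 9.
- The four phenols of 1 are silylated (TBSCl, imidazole, DMF) to 5,7,3',4'-tetra-O-TBS-catechin F2.
- TFA in CH2Cl2 at 0 °C removes the peri-strained 5-O-silyl group, a selectivity recalled as reported for silylated flavan-3-ols (to be verified on this substrate), giving 7,3',4'-tri-O-TBS-catechin F3.
- The freed phenol is benzylated (BnBr, K2CO3, acetone, 23 °C) to 5-O-benzyl-7,3',4'-tri-O-TBS-catechin F4.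
- Bu4NF buffered with AcOH in THF gives 5-O-benzyl-(+)-catechin F5, in which ring A has a single free phenol.
- F5 is then taken through the conditions of steps 2 to 4: its phenylboronate 5-O-benzylcatechin 3',4'-O-phenylboronate F6 and the 7-O-aroyl boronate F7 form in the flask, pinacol releases 5-O-benzyl-7-O-[3,4,5-tris(benzyloxy)benzoyl]catechin F8, the directed acylation gives 5-O-benzyl-7,3'-di-O-[3,4,5-tris(benzyloxy)benzoyl]catechin F9, and hydrogenolysis, now of seven benzyl ethers, gives 9.

Step 4 (risks: stalled debenzylation on a hexabenzyl substrate, or galloyl migration to O4' during long exposure to the catalyst). The fallback sets out from 8 and comes back at 9. It replaces reductive cleavage by Lewis-acid dealkylation: BCl3 (excess) with pentamethylbenzene as a non-basic benzyl-cation scavenger in CH2Cl2 at −78 °C, quenched cold with MeOH. This is a known way to cleave aryl benzyl ethers while leaving aryl esters alone, and the medium stays acidic throughout. Its own risk is acid ionisation of the chroman C2–O1 bond, which would epimerise C2. It makes no new compound (F0).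

**Further compounds**

F1 | step 3 | 7,4'-di-O-[3,4,5-tris(benzyloxy)benzoyl]-(+)-catechin (2R,3S) | O=C(Oc1cc(O)c2c(c1)O[C@H](c1ccc(OC(=O)c3cc(OCc4ccccc4)c(OCc4ccccc4)c(OCc4ccccc4)c3)c(O)c1)[C@@H](O)C2)c1cc(OCc2ccccc2)c(OCc2ccccc2)c(OCc2ccccc2)c1
F2 | step 2 | 5,7,3',4'-tetra-O-(tert-butyldimethylsilyl)-(+)-catechin (2R,3S) | CC(C)(C)[Si](C)(C)Oc1cc(O[Si](C)(C)C(C)(C)C)c2c(c1)O[C@H](c1ccc(O[Si](C)(C)C(C)(C)C)c(O[Si](C)(C)C(C)(C)C)c1)[C@@H](O)C2
F3 | step 2 | 7,3',4'-tri-O-(tert-butyldimethylsilyl)-(+)-catechin (2R,3S) | CC(C)(C)[Si](C)(C)Oc1cc(O)c2c(c1)O[C@H](c1ccc(O[Si](C)(C)C(C)(C)C)c(O[Si](C)(C)C(C)(C)C)c1)[C@@H](O)C2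
F4 | step 2 | 5-O-benzyl-7,3',4'-tri-O-(tert-butyldimethylsilyl)-(+)-catechin (2R,3S) | CC(C)(C)[Si](C)(C)Oc1cc(OCc3ccccc3)c2c(c1)O[C@H](c1ccc(O[Si](C)(C)C(C)(C)C)c(O[Si](C)(C)C(C)(C)C)c1)[C@@H](O)C2
F5 | step 2 | 5-O-benzyl-(+)-catechin (2R,3S) | Oc1cc(OCc3ccccc3)c2c(c1)O[C@H](c1ccc(O)c(O)c1)[C@@H](O)C2
F6 | step 2 | 5-O-benzylcatechin 3',4'-O-phenylboronate (2R,3S) | Oc1cc(OCc5ccccc5)c2c(c1)O[C@H](c1ccc3OB(c4ccccc4)Oc3c1)[C@@H](O)C2
F7 | step 2 | 5-O-benzyl-7-O-[3,4,5-tris(benzyloxy)benzoyl]catechin 3',4'-O-phenylboronate (2R,3S) | O=C(Oc1cc(OCc5ccccc5)c2c(c1)O[C@H](c1ccc3OB(c4ccccc4)Oc3c1)[C@@H](O)C2)c1cc(OCc2ccccc2)c(OCc2ccccc2)c(OCc2ccccc2)c1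
F8 | step 2 | 5-O-benzyl-7-O-[3,4,5-tris(benzyloxy)benzoyl]-(+)-catechin (2R,3S) | O=C(Oc1cc(OCc3ccccc3)c2c(c1)O[C@H](c1ccc(O)c(O)c1)[C@@H](O)C2)c1cc(OCc2ccccc2)c(OCc2ccccc2)c(OCc2ccccc2)c1
F9 | step 2 | 5-O-benzyl-7,3'-di-O-[3,4,5-tris(benzyloxy)benzoyl]-(+)-catechin (2R,3S) | O=C(Oc1cc(OCc5ccccc5)c2c(c1)O[C@H](c1ccc(O)c(OC(=O)c3cc(OCc4ccccc4)c(OCc4ccccc4)c(OCc4ccccc4)c3)c1)[C@@H](O)C2)c1cc(OCc2ccccc2)c(OCc2ccccc2)c(OCc2ccccc2)c1
F0 | step 4 | none | none
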